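L slows as it goes, more than one time constant allows: the 80.9% left in the amber run at 0.500 h, compounded to 3.00 h, gives 28.0%, yet the reading is 42.0%, higher. So I reckon in g, the inverse of f, where f is the fraction of L left, and x is X charged over L charged.

common to all: L 0.050 M
- amber: X 0.019 M; run made earlier
- red: X 0.028 M; run made earlier
- flask: time 4.0 h

| run | time / h | J / % | L / % |
|---|---|---|---|
| amber | 0.500 | 6.2 | 80.9 |
| amber | 1.00 | 6.9 | 68.6 |
| amber | 1.33 | 10.7 | 60.5 |
| amber | 2.00 | 10.8 | 49.6 |
| amber | 2.50 | 12.1 | 47.5 |
| amber | 3.00 | 13.3 | 42.0 |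
| red | 0.500 | 7.9 | 79.3 |
| red | 1.00 | 11.6 | 63.3 |
| red | 1.33 | 13.6 | 58.2 |
| red | 2.00 | 15.6 | 51.0 |
| red | 2.50 | 20.1 | 43.1 |
| red | 3.00 | 20.0 | 40.3 |

(scatter of a reading: 1 percentage point)

- the concentration of X at which the part of the L that has reacted at 4.0 h is just 70%, in M

- the amount of X is what is sought; it is there from the start
- a reading or a percentage of J counts all its forms, free or not

At 3.00 h, amber has x = 0.380 and g = 2.38; red has x = 0.560 and g = 2.48. Drawn back to no X, these scattered readings give my estimate of the self-clock s, the rate at which g climbs with no X present (a second-order loss):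

s = 0.390 h⁻¹

Start with no X: at 4.0 h, g = 2.56, so 60.9% of L is used, less than the 70% wanted. At 3.00 h, J per x reads 0.357 in red and 0.350 in amber; I assume that the red value holds at 4.0 h.

First extreme, J made last, on top of that loss: j = 9.08% of the L charged, so X = 0.0127 M.

Second extreme, J made first, the clock running on the rest: j = 43.7% of the L charged, so X = 0.0611 M.

The red run reads 68.0% of its 3.00 h J by 1.33 h, so J comes early but not at once, and I commit to the middle, 0.0369 M.

The forecast says 0.033 M, from 0.026 M to 0.044 M, lower than mine: “The dependence is shallow, so the uncertainty is large.”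

The flask gives 0.0378 M.

    L + X → Z + J (k = 6.80 L mol⁻¹ h⁻¹)
    X + Z ⇌ G, settled at all times (K = 33600 L mol⁻¹)
    2 L → E (k = 3.60 L mol⁻¹ h⁻¹)
    X + J ⇌ D, settled at all times (K = 10.4 L mol⁻¹)

In the flask, at 4.00 h, L + X uses L at 0.58 of the rate of 2 L into E. The self-clock, kept at 0.390 h⁻¹, carries this flask further: at 12.0 h its line by itself has 82.4% of L used, and the flask stands at 87.2%.

(The numbers in the tables are calculated with constants of no real substance, and the scatter is random.)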